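**Remarks on the chemistry (assumptions)**
- Rings are lettered A to F in the order in which they occur in the SMILES of the target; the target (C36H26O21) has no stereocentre and no configurationally stable axis.
- The key-step structures were checked atom by atom against ring B and need no correction. Two design changes are made: the quinone is formed completely from the 2-alkoxyphenol before the nucleophile is added, and the outer hydroxyl of ring B is capped as a methyl ether, so that one kind of protecting group is carried to the end.
- 5-Fluoro-1,2,3-trimethoxybenzene, 4-bromo-2,6-dimethoxyphenol and (3,4,5-trimethoxyphenyl)boronic acid are taken to be catalogue chemicals.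

## Structural features

The target is a linear chain of six benzene rings held together only by five diaryl ether oxygens. There is no C–C bond between rings and no stereocentre, so no configuration has to be set and no stereocentres stand next to each other. Ring A is a 2,4,6-trihydroxyphenyl ether and ring F a 3,4,5-trihydroxyphenyl ether. Rings B and D are 3,5-dihydroxy-1,4-phenylene dioxy units. Rings C and E are penta-oxygenated, with ether oxygens on C1 and C2, hydroxyls on C3 to C5 and a single C–H at C6. The sixteen free hydroxyls, above all the three adjacent ones on rings C, E and F, are oxidised easily by air in base, so they stay masked until the last step and the free polyphenol is handled under argon. The real difficulty is the five aryl–oxygen bonds between electron-rich rings: each ether oxygen has two ortho oxygen substituents on one of its rings, and the B–O–C and D–O–E bonds carry a third ortho substituent on the other ring. The key step exploits ring B: C1 carries the oxygen from ring A and is flanked by C2–H and C6–H, while C3, C4 and C5 opposite carry three adjacent oxygens. This is the pattern left when a phenol oxygen adds to C5 of a 3-alkoxy-ortho-quinone.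

## Logic of the disconnections

**22 ⇒ 21.** The sixteen O–H bonds are traced back to O–CH3 bonds. Free phenols would not survive the basic and oxidising coupling steps, and a single kind of ether allows one global deprotection. The forward step must cleave every methyl ether without touching the five aryl–O–aryl bonds.

**21 ⇒ 14 + 20.** The bond cut joins the oxygen on C2 of ring C to C1 of ring D. This divides the hexamer into two trimers of equal size, and C1 of ring D has two ortho hydrogens, so the steric load lies on one partner only. The forward step is a copper-mediated O-arylation of a phenol with two ortho substituents by an electron-rich aryl bromide.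

**14 ⇒ 12 ⇒ 8 + 11.** The C2–O bond of ring C is first exchanged for a C2–CHO bond, then the bond between the central oxygen of ring B and C1 of ring C is cut. The formyl group activates the ortho fluoride for substitution and afterwards becomes exactly the hydroxyl needed for the union. Ring C arrives with all its oxygens in place. The forward steps need substitution at an electron-rich fluoroarene by a hindered phenoxide and an aryl-migration oxidation that spares the other rings.

**20 ⇒ 18 + 19, then 18 ⇒ 16 ⇒ 15 + 11.** The bond between the oxygen on C2 of ring E and C1 of ring F is cut first, then the same formyl-for-hydroxyl exchange and fluoride displacement as above. 11 serves for ring E as it does for ring C, and 15 brings ring D with its bromide. The etherification with 19 must leave the aryl bromide alone.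

**11 ⇒ 9.** The C–CHO bond is cut. The position between fluorine and methoxy is the most acidic one, so the forward step is a directed lithiation followed by formylation, run cold to prevent aryne formation.

**8 ⇒ 7 ⇒ 6.** The O–CH3 bond on the outer oxygen of ring B is cut, then the two O–H bonds are traced back to the two carbonyls. This leaves only the central oxygen free for the bond to ring C. The forward methylation must distinguish two neighbouring hydroxyls.

**6 ⇒ 3 + 4 (through 5).** Two bonds of ring B are cut: the bond from C1 to the oxygen of ring A, and the C–O bond of the outer oxygen. Ring B is reduced to a phenol with one alkoxy group, and the hindered A–O–B ether needs no aryl halide. The forward step needs oxygenation at the one free ortho carbon of 4, addition of 3 through oxygen at C5 of 5, and survival of electron-rich 3 under O2.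

**3 ⇒ 1 (through 2).** The C–O bond of the phenol is exchanged for a C–CHO bond. 1 is cheap and carries the three methoxy groups that drive the aryl migration.

## Other disconnections considered

**Alternative 1:** The cut removes ring D itself (bonds C2–C3, C3–C4 and C6–C1). The hexamer falls into 3-ethoxy-4-[3,4,5-trimethoxy-2-(3,4,5-trimethoxyphenoxy)phenoxy]cyclobut-2-en-1-one A2, which carries rings E and F, and the ethynyl ether of 14, A3. On heating, A2 should open to a vinylketene that adds to A3; four-electron ring opening and 6π closure would then give A1, the hexamer with ring D as a 3-hydroxy-5-ethoxy unit (Danheiser benzannulation).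
- In favour: both ether bonds to ring D exist before the ring does, so no aryl–oxygen bond has to be made at ring D, and the ring D pattern follows from the polarity of ketene and ynol ether. On convergence (3 + 3) it is the equal of the chosen plan; on avoiding a late copper-mediated etherification it is the better.
- Against: A2 belongs to no common class. A hindered, electron-rich phenoxide would have to be placed on the sp3 carbon of a 3-alkoxycyclobutenone, and the phenol needed for this is itself the product of steps 5 and 8 to 10. A3 needs strongly basic eliminations on a trimer. An aryloxyacetylene is a weaker ketenophile than an alkyl or silyl ynol ether, and the cascade needs heat, at which the aryloxy-substituted vinylketene may take other paths.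
- Comparison: mechanistically it is a pericyclic cascade set against a polar copper-mediated substitution that has close analogy on diaryl ethers. A2 and A3 each add about two steps to trimers the chosen route already makes, and A1 still needs global dealkylation. The A–B bond is not addressed and would still call for step 2.

**Alternative 2:** The cut is the ring A bond between the ether carbon and the neighbouring C–OH carbon. Forward, KOMe in methanol should open 6-{[4-(benzyloxy)-3,5-dimethoxyphenoxy]methyl}-4-methoxy-2H-pyran-2-one A5 to a keto ester whose aryloxy-bearing carbanion attacks the ester carbonyl, closing ring A as 2-[4-(benzyloxy)-3,5-dimethoxyphenoxy]-5-methoxybenzene-1,3-diol A4.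
- In favour: the A–O–B bond is made by simple alkylation of an unhindered phenol with a bromomethylpyrone, and no electron-rich phenol is exposed to an oxidant. On the safety of the C–O bond formation it is the better of the two plans.
- Against: the most acidic position of the opened chain is the methylene between enol ether and ketone, not the aryloxymethyl group, so the productive carbanion is a minor, reversibly formed species. The ring B phenol and the pyrone bromide must each be prepared. A4 needs two O-methylations and a hydrogenolysis before it reaches 8.
- Comparison: that is about seven steps to 8 against four in the chosen route. Like the chosen key step it builds only the A–B unit, so the two are equal in what they leave to be done for rings C to F. The chosen step forms two bonds of ring B from two simple phenols, while this one forms one C–C bond of ring A.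

**Alternative 3:** The cut is the three C4–O bonds of rings C, E and F. Forward, H2O2 with acid would convert the trialdehyde A7 (a formyl group at C4 of rings C, E and F, thirteen methyl ethers) into the triphenol A6 in one operation.
- In favour: each formyl group sits para to the carbon that carries the B–O–C, D–O–E or E–O–F oxygen, so these hindered ethers could all be made by fluoride displacement with the strongest activation available. The three hydroxyls set free need no further handling, and three fewer methyl ethers remain for the last step; on that point it is the better.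
- Against: rings C and E would need 4-fluorobenzaldehydes with two ortho methoxy groups and an additional ortho oxygen, which are not available and take several steps each. A formyl group between two methoxy groups is a weak activator. A threefold oxidation on a hexamer risks partial conversion, and the products are para-alkoxyphenols that excess peroxide can take on to quinones.
- Comparison: the chosen plan uses the same formyl-activation and aryl-migration logic (steps 6 to 9), but with an ortho formyl group, once per fragment, on small molecules, and the hydroxyl set free is at once the nucleophile for the next ether. On mechanism the two are equal. On step economy the chosen plan should be shorter because 11 is one step from 9.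

Key step: step 2

## Route

**Step 1**
Reactants: 1 2,4,6-trimethoxybenzaldehyde
Product: 3 2,4,6-trimethoxyphenol, via 2,4,6-trimethoxyphenyl formate 2 (not isolated)
Conditions: 30% aq. H2O2 (1.3 equiv), H2SO4 (cat.), MeOH, 0 °C to rt, Ar
Reagents that add atoms: hydrogen peroxide, OO
Why: Acid-catalysed Dakin oxidation: H2O2 adds to the protonated aldehyde, the aryl group (two ortho and one para methoxy) migrates to oxygen, and formate 2 is methanolysed in the same flask; argon limits air oxidation of 3.

**Step 2**
Reactants: 4 guaiacol (2-methoxyphenol); 3 2,4,6-trimethoxyphenol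
Product: 6 3-methoxy-5-(2,4,6-trimethoxyphenoxy)cyclohexa-3,5-diene-1,2-dione, via 3-methoxy-ortho-quinone 5 (not isolated)
Conditions: 4 (1.5 equiv), [Cu(MeCN)4]PF6 (10 mol%), N,N'-di-tert-butylethylenediamine (20 mol%), O2 (1 atm), 4 Å MS, CH2Cl2, rt, until 4 is consumed; then 3 (1.0 equiv) in CH2Cl2 by syringe pump, O2, rt
Reagents that add atoms: dioxygen, O=O
Why: Monovalent copper, the diamine and O2 should form a side-on peroxo dicopper species (both metals divalent) that binds the phenolate of 4 and transfers one oxygen atom to its only free ortho carbon, as tyrosinase does, after which the copper catecholate is oxidised and released as quinone 5. Because 4 is consumed before 3 enters the flask, 5 meets only the intended nucleophile, which removes homo-coupling of 4 as a competing path. The phenolate oxygen of 3 adds in 1,4-fashion to C5 of 5, the β-carbon of the enone formed with the C1 carbonyl; C4 is deactivated because the 3-methoxy group turns the C2 carbonyl into a vinylogous ester, and C6 would require a 1,6-addition next to a carbonyl. Attack through carbon is excluded because both ortho carbons and the para carbon of 3 carry methoxy groups, and for the same reason 3 cannot itself be ortho-oxygenated. The copper-bound catecholate adduct is reoxidised by O2 to 6, a doubly vinylogous ester that is too electron-rich to take up a second phenol. The closest known reaction type is the copper-catalysed aerobic coupling of ortho-quinones with phenols to aryloxy-ortho-quinones, joined to the ortho-oxygenation of a phenol under the same catalyst. No ring is closed and no stereocentre is formed. The step needs cross- over homo-coupling (secured by the order of addition), C5 over C4 attack (secured by the 3-methoxy group) and survival of 3 under oxidising conditions (slow addition into an excess of 5).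

**Step 3**
Reactants: 6 3-methoxy-5-(2,4,6-trimethoxyphenoxy)cyclohexa-3,5-diene-1,2-dione
Product: 7 3-methoxy-5-(2,4,6-trimethoxyphenoxy)benzene-1,2-diol
Conditions: Na2S2O4 (3 equiv), EtOAc/H2O, rt, Ar
Reagents that add atoms: none
Why: Two-electron reduction of the ortho-quinone by dithionite in a two-phase system gives the catechol; the ethers are inert, and exclusion of air keeps 7 from reverting to 6.

**Step 4**
Reactants: 7 3-methoxy-5-(2,4,6-trimethoxyphenoxy)benzene-1,2-diol
Product: 8 2,6-dimethoxy-4-(2,4,6-trimethoxyphenoxy)phenol
Conditions: MeI (1.05 equiv), K2CO3 (1.0 equiv), degassed DMF, 0 °C to rt, Ar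
Reagents that add atoms: iodomethane, CI
Why: Williamson etherification under mono-deprotonation: the outer hydroxyl is meta to both the methoxy and the aryloxy group, so it should be the more acidic, and it is the less hindered, whereas the central hydroxyl lies between two oxygen substituents and para to the aryloxy donor; the mirror symmetry of 8 makes the site of methylation easy to check.

**Step 5**
Reactants: 9 5-fluoro-1,2,3-trimethoxybenzene
Product: 11 6-fluoro-2,3,4-trimethoxybenzaldehyde, via (6-fluoro-2,3,4-trimethoxyphenyl)lithium 10 (not isolated)
Conditions: n-BuLi (1.1 equiv), THF, −78 °C; DMF (1.5 equiv), −78 °C to 0 °C; aq. HCl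
Reagents that add atoms: N,N-dimethylformamide, CN(C)C=O
Why: Directed ortho-metalation: the two equivalent C–H bonds of 9 lie between fluorine and a methoxy group and are the most acidic, lithiation at −78 °C avoids loss of LiF to an aryne, and aryllithium 10 is formylated by DMF.

**Step 6**
Reactants: 8 2,6-dimethoxy-4-(2,4,6-trimethoxyphenoxy)phenol; 11 6-fluoro-2,3,4-trimethoxybenzaldehyde
Product: 12 6-[2,6-dimethoxy-4-(2,4,6-trimethoxyphenoxy)phenoxy]-2,3,4-trimethoxybenzaldehyde
Conditions: Cs2CO3 (1.5 equiv), dry DMSO, 110 °C, Ar
Reagents that add atoms: none
Why: Nucleophilic aromatic substitution by addition–elimination: the phenoxide of 8 attacks the fluorine-bearing carbon ortho to the formyl group, which takes up the charge of the Meisenheimer intermediate; the methoxy group para to fluorine is the middle one of three and is twisted out of conjugation, so it deactivates little, and fluoride is displaced much faster than methoxide.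

**Step 7**
Reactants: 12 6-[2,6-dimethoxy-4-(2,4,6-trimethoxyphenoxy)phenoxy]-2,3,4-trimethoxybenzaldehyde
Product: 14 6-[2,6-dimethoxy-4-(2,4,6-trimethoxyphenoxy)phenoxy]-2,3,4-trimethoxyphenol, via 6-[2,6-dimethoxy-4-(2,4,6-trimethoxyphenoxy)phenoxy]-2,3,4-trimethoxyphenyl formate 13 (not isolated)
Conditions: 30% aq. H2O2 (1.5 equiv), H2SO4 (cat.), MeOH/CH2Cl2, 0 °C to rt, Ar
Reagents that add atoms: hydrogen peroxide, OO
Why: Acid-catalysed Dakin oxidation as in step 1: the formyl carbon again lies between two oxygen-bearing carbons, migration of the aryl group gives formate 13, and its methanolysis frees the ring C hydroxyl at C2; dilute H2O2 with a trace of acid is not expected to hydroxylate the trimethoxyphenyl ring A.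

**Step 8**
Reactants: 15 4-bromo-2,6-dimethoxyphenol; 11 6-fluoro-2,3,4-trimethoxybenzaldehyde
Product: 16 6-(4-bromo-2,6-dimethoxyphenoxy)-2,3,4-trimethoxybenzaldehyde
Conditions: Cs2CO3 (1.5 equiv), dry DMSO, 110 °C, Ar
Reagents that add atoms: none
Why: The same addition–elimination as in step 6 with a simpler phenoxide; no metal is present, so the aryl bromide is untouched.

**Step 9**
Reactants: 16 6-(4-bromo-2,6-dimethoxyphenoxy)-2,3,4-trimethoxybenzaldehyde
Product: 18 6-(4-bromo-2,6-dimethoxyphenoxy)-2,3,4-trimethoxyphenol, via 6-(4-bromo-2,6-dimethoxyphenoxy)-2,3,4-trimethoxyphenyl formate 17 (not isolated)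
Conditions: 30% aq. H2O2 (1.5 equiv), H2SO4 (cat.), MeOH/CH2Cl2, 0 °C to rt, Ar
Reagents that add atoms: hydrogen peroxide, OO
Why: Dakin oxidation as in steps 1 and 7; the aryl bromide and the ethers are inert to H2O2 with acid, and methanolysis of formate 17 frees the ring E hydroxyl at C2.

**Step 10**
Reactants: 18 6-(4-bromo-2,6-dimethoxyphenoxy)-2,3,4-trimethoxyphenol; 19 (3,4,5-trimethoxyphenyl)boronic acid
Product: 20 5-bromo-1,3-dimethoxy-2-[3,4,5-trimethoxy-2-(3,4,5-trimethoxyphenoxy)phenoxy]benzene
Conditions: 19 (2.5 equiv), Cu(OAc)2 (1.0 equiv), pyridine (5 equiv), 4 Å MS, CH2Cl2, dry air, rt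
Reagents that add atoms: none
Why: Chan–Lam oxidative etherification: the electron-rich boronic acid 19, free of ortho substituents, transmetalates to divalent copper, the hindered phenoxide of 18 binds, and oxidation to trivalent copper triggers C–O reductive elimination at room temperature, with O2 returning the metal to the divalent state; the aryl bromide does not react under these conditions.

**Step 11**
Reactants: 14 6-[2,6-dimethoxy-4-(2,4,6-trimethoxyphenoxy)phenoxy]-2,3,4-trimethoxyphenol; 20 5-bromo-1,3-dimethoxy-2-[3,4,5-trimethoxy-2-(3,4,5-trimethoxyphenoxy)phenoxy]benzene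
Product: 21 hexadecamethyl ether of 22 (rings A to F joined as in the target, every hydroxyl as OCH3)
Conditions: 20 (1.3 equiv), CuI (20 mol%), picolinic acid (40 mol%), K3PO4 (2 equiv), DMSO, 100 °C, Ar
Reagents that add atoms: none
Why: Ullmann-type copper-catalysed O-arylation: the bromide of 20 has two ortho hydrogens, so the steric load lies only on the phenoxide of 14, the situation for which picolinate-ligated monovalent copper is suited; oxidative addition of the aryl bromide to the copper phenoxide and reductive elimination form the bond between the ring C oxygen and ring D.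

**Step 12**
Reactants: 21 hexadecamethyl ether of 22
Product: 22 2-{3,5-dihydroxy-4-[3,4,5-trihydroxy-2-(3,5-dihydroxy-4-{3,4,5-trihydroxy-2-(3,4,5-trihydroxyphenoxy)phenoxy}phenoxy)phenoxy]phenoxy}benzene-1,3,5-triol (CNP0114537.0)
Conditions: BBr3 (40 equiv), CH2Cl2, −78 °C to rt; MeOH then H2O, 0 °C; work-up under Ar
Reagents that add atoms: none
Why: Lewis acid-mediated cleavage of aryl methyl ethers: boron binds each ether oxygen and bromide attacks the methyl carbon in an SN2 step, which is not possible at the sp2 carbons of the five diaryl ethers; hydrolysis of the aryl borates frees the sixteen phenols, and work-up under argon protects the pyrogallol units.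

## Compound list

1 | 2,4,6-trimethoxybenzaldehyde | COc1cc(OC)c(C=O)c(OC)c1 | starting material
2 | 2,4,6-trimethoxyphenyl formate | COc1cc(OC)c(OC=O)c(OC)c1 | intermediate
3 | 2,4,6-trimethoxyphenol | COc1cc(OC)c(O)c(OC)c1 | intermediate
4 | guaiacol (2-methoxyphenol) | COc1ccccc1O | starting material
5 | 3-methoxy-ortho-quinone (3-methoxycyclohexa-3,5-diene-1,2-dione) | COC1=CC=CC(=O)C1=O | intermediate
6 | 3-methoxy-5-(2,4,6-trimethoxyphenoxy)cyclohexa-3,5-diene-1,2-dione | COC1=CC(Oc2c(OC)cc(OC)cc2OC)=CC(=O)C1=O | intermediate
7 | 3-methoxy-5-(2,4,6-trimethoxyphenoxy)benzene-1,2-diol | COc1cc(Oc2c(OC)cc(OC)cc2OC)cc(O)c1O | intermediate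
8 | 2,6-dimethoxy-4-(2,4,6-trimethoxyphenoxy)phenol | COc1cc(Oc2c(OC)cc(OC)cc2OC)cc(OC)c1O | intermediate
9 | 5-fluoro-1,2,3-trimethoxybenzene | COc1cc(F)cc(OC)c1OC | starting material
10 | (6-fluoro-2,3,4-trimethoxyphenyl)lithium | [Li]c1c(F)cc(OC)c(OC)c1OC | intermediate
11 | 6-fluoro-2,3,4-trimethoxybenzaldehyde | COc1cc(F)c(C=O)c(OC)c1OC | intermediate
12 | 6-[2,6-dimethoxy-4-(2,4,6-trimethoxyphenoxy)phenoxy]-2,3,4-trimethoxybenzaldehyde | COc1cc(OC)c(Oc2cc(OC)c(Oc3cc(OC)c(OC)c(OC)c3C=O)c(OC)c2)c(OC)c1 | intermediate
13 | 6-[2,6-dimethoxy-4-(2,4,6-trimethoxyphenoxy)phenoxy]-2,3,4-trimethoxyphenyl formate | COc1cc(OC)c(Oc2cc(OC)c(Oc3cc(OC)c(OC)c(OC)c3OC=O)c(OC)c2)c(OC)c1 | intermediate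
14 | 6-[2,6-dimethoxy-4-(2,4,6-trimethoxyphenoxy)phenoxy]-2,3,4-trimethoxyphenol | COc1cc(OC)c(Oc2cc(OC)c(Oc3cc(OC)c(OC)c(OC)c3O)c(OC)c2)c(OC)c1 | intermediate
15 | 4-bromo-2,6-dimethoxyphenol | COc1cc(Br)cc(OC)c1O | starting material
16 | 6-(4-bromo-2,6-dimethoxyphenoxy)-2,3,4-trimethoxybenzaldehyde | COc1cc(Br)cc(OC)c1Oc1cc(OC)c(OC)c(OC)c1C=O | intermediate
17 | 6-(4-bromo-2,6-dimethoxyphenoxy)-2,3,4-trimethoxyphenyl formate | COc1cc(Br)cc(OC)c1Oc1cc(OC)c(OC)c(OC)c1OC=O | intermediate
18 | 6-(4-bromo-2,6-dimethoxyphenoxy)-2,3,4-trimethoxyphenol | COc1cc(Br)cc(OC)c1Oc1cc(OC)c(OC)c(OC)c1O | intermediate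
19 | (3,4,5-trimethoxyphenyl)boronic acid | COc1cc(B(O)O)cc(OC)c1OC | starting material
20 | 5-bromo-1,3-dimethoxy-2-[3,4,5-trimethoxy-2-(3,4,5-trimethoxyphenoxy)phenoxy]benzene | COc1cc(Br)cc(OC)c1Oc1cc(OC)c(OC)c(OC)c1Oc1cc(OC)c(OC)c(OC)c1 | intermediate
21 | hexadecamethyl ether of 22 (every hydroxyl of rings A to F as OCH3) | COc1cc(OC)c(Oc2cc(OC)c(Oc3cc(OC)c(OC)c(OC)c3Oc3cc(OC)c(Oc4cc(OC)c(OC)c(OC)c4Oc4cc(OC)c(OC)c(OC)c4)c(OC)c3)c(OC)c2)c(OC)c1 | intermediate
22 | 2-{3,5-dihydroxy-4-[3,4,5-trihydroxy-2-(3,5-dihydroxy-4-{3,4,5-trihydroxy-2-(3,4,5-trihydroxyphenoxy)phenoxy}phenoxy)phenoxy]phenoxy}benzene-1,3,5-triol (CNP0114537.0) | Oc1cc(O)c(Oc2cc(O)c(Oc3cc(O)c(O)c(O)c3Oc3cc(O)c(Oc4cc(O)c(O)c(O)c4Oc4cc(O)c(O)c(O)c4)c(O)c3)c(O)c2)c(O)c1 | target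

## Step count and least certain steps

Total: 12 steps. Longest linear sequence: 8 steps (steps 1, 2, 3, 4, 6, 7, 11 and 12, from 1 to 22). Steps 5 and 8 to 10 are side branches that join at steps 6 and 11.

**Step 2 (key step).** The most likely failures are oxidation of the very electron-rich 3 by the copper–dioxygen system to a para-quinone with loss of its para methyl group, and decay of the reactive quinone 5 by self-condensation before it is captured. Both reduce the share of cross-coupled product. Residual homo-coupling of 4 would arise if its oxygenation were incomplete when 3 is added. The fallback sets out from 3 and comes back at 8, replacing steps 2 to 4. Compound 15 is O-benzylated (BnBr, K2CO3, DMF) to 2-(benzyloxy)-5-bromo-1,3-dimethoxybenzene F1. Ullmann etherification of 3 with F1 (CuI, picolinic acid, K3PO4, DMSO, 100 °C) should give 2-[4-(benzyloxy)-3,5-dimethoxyphenoxy]-1,3,5-trimethoxybenzene F2. Hydrogenolysis (H2, Pd/C, EtOAc) then frees the central hydroxyl and gives 8.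

**Step 4.** Methylation may occur at the wrong oxygen or twice, because the two hydroxyls differ only moderately in acidity and the mono-anion is shared through a hydrogen bond. Reoxidation of the catechol in base is a second loss channel. The fallback sets out from 7 and comes back at 8. Exhaustive methylation (excess MeI, K2CO3, acetone) gives 1,2,3-trimethoxy-5-(2,4,6-trimethoxyphenoxy)benzene F3. The middle methoxy group of the 1,2,3-trimethoxy array is then cleaved selectively with AlCl3 in CH2Cl2; this relies on chelation of aluminium between neighbouring oxygens and on the strained out-of-plane position of that group, and it gives 8.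

**Step 6 (step 8 is the same reaction with a simpler nucleophile and serves as its test).** Addition of a phenoxide with two ortho substituents to a fluoroarene carrying three donor groups may be slow. At the temperature then needed, displacement of the methoxy groups ortho and para to the formyl group and O-demethylation by the phenoxide can compete. The fallback sets out from 8 and comes back at 12. Purchased 5-bromo-1,2,3-trimethoxybenzene is formylated (Cl2CHOMe, TiCl4, CH2Cl2, 0 °C, Rieche formylation) to 6-bromo-2,3,4-trimethoxybenzaldehyde F4. F4 is coupled with 8 under Ullmann conditions (CuI, picolinic acid, K3PO4, DMSO, 90 °C), in which the ortho formyl group assists the copper insertion, to give 12.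

**Step 11.** The union of two trimers may stall, because the phenoxide is hindered and the bromide is electron-rich. Slow coupling leaves room for hydrodebromination of 20 and for oxidative decay of the phenoxide at 100 °C. The fallback sets out from 20 and comes back at 21. Bromine–lithium exchange (n-BuLi, THF, −78 °C), borylation with B(OiPr)3 and aqueous acid give {3,5-dimethoxy-4-[3,4,5-trimethoxy-2-(3,4,5-trimethoxyphenoxy)phenoxy]phenyl}boronic acid F5. Chan–Lam coupling of F5 with 14 under the conditions of step 10 (Cu(OAc)2, pyridine, 4 Å MS, CH2Cl2, air, rt) then forms 21 at room temperature.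

**Step 12.** Cleavage of sixteen ethers may stop short and leave partly methylated material. The very polar, air-sensitive polyphenol may also be lost or oxidised during aqueous work-up and purification. The fallback sets out from 21 and comes back at 22. After BBr3 and a methanol quench, the crude polyphenol is acetylated without purification (Ac2O, pyridine, DMAP) to the hexadecaacetate of 22 F6. F6 is stable, can be purified on silica and separated from under-demethylated material. Acid methanolysis (HCl in MeOH, Ar, rt) then releases 22.

## Further compounds

F1 | step 2 | 2-(benzyloxy)-5-bromo-1,3-dimethoxybenzene | COc1cc(Br)cc(OC)c1OCc1ccccc1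
F2 | step 2 | 2-[4-(benzyloxy)-3,5-dimethoxyphenoxy]-1,3,5-trimethoxybenzene | COc1cc(OC)c(Oc2cc(OC)c(OCc3ccccc3)c(OC)c2)c(OC)c1
F3 | step 4 | 1,2,3-trimethoxy-5-(2,4,6-trimethoxyphenoxy)benzene | COc1cc(OC)c(Oc2cc(OC)c(OC)c(OC)c2)c(OC)c1
F4 | step 6 | 6-bromo-2,3,4-trimethoxybenzaldehyde | COc1cc(Br)c(C=O)c(OC)c1OC
F5 | step 11 | {3,5-dimethoxy-4-[3,4,5-trimethoxy-2-(3,4,5-trimethoxyphenoxy)phenoxy]phenyl}boronic acid | COc1cc(B(O)O)cc(OC)c1Oc1cc(OC)c(OC)c(OC)c1Oc1cc(OC)c(OC)c(OC)c1
F6 | step 12 | hexadecaacetate of 22 (every hydroxyl of rings A to F as acetate) | CC(=O)Oc1cc(OC(C)=O)c(Oc2cc(OC(C)=O)c(Oc3cc(OC(C)=O)c(OC(C)=O)c(OC(C)=O)c3Oc3cc(OC(C)=O)c(Oc4cc(OC(C)=O)c(OC(C)=O)c(OC(C)=O)c4Oc4cc(OC(C)=O)c(OC(C)=O)c(OC(C)=O)c4)c(OC(C)=O)c3)c(OC(C)=O)c2)c(OC(C)=O)c1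
A1 | alternative 1 | hexamer with ring D as 3-hydroxy-5-ethoxy unit and all other hydroxyls as methyl ethers | COc1cc(OC)c(Oc2cc(OC)c(Oc3cc(OC)c(OC)c(OC)c3Oc3cc(O)c(Oc4cc(OC)c(OC)c(OC)c4Oc4cc(OC)c(OC)c(OC)c4)c(OCC)c3)c(OC)c2)c(OC)c1
A2 | alternative 1 | 3-ethoxy-4-[3,4,5-trimethoxy-2-(3,4,5-trimethoxyphenoxy)phenoxy]cyclobut-2-en-1-one (racemic) | CCOC1=CC(=O)C1Oc1cc(OC)c(OC)c(OC)c1Oc1cc(OC)c(OC)c(OC)c1
A3 | alternative 1 | ethynyl ether of 14 | COc1cc(OC)c(Oc2cc(OC)c(Oc3cc(OC)c(OC)c(OC)c3OC#C)c(OC)c2)c(OC)c1
A4 | alternative 2 | 2-[4-(benzyloxy)-3,5-dimethoxyphenoxy]-5-methoxybenzene-1,3-diol | COc1cc(O)c(Oc2cc(OC)c(OCc3ccccc3)c(OC)c2)c(O)c1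
A5 | alternative 2 | 6-{[4-(benzyloxy)-3,5-dimethoxyphenoxy]methyl}-4-methoxy-2H-pyran-2-one | COC1=CC(=O)OC(COc2cc(OC)c(OCc3ccccc3)c(OC)c2)=C1
A6 | alternative 3 | triphenol with free hydroxyl at C4 of rings C, E and F and thirteen methyl ethers | COc1cc(OC)c(Oc2cc(OC)c(Oc3cc(OC)c(O)c(OC)c3Oc3cc(OC)c(Oc4cc(OC)c(O)c(OC)c4Oc4cc(OC)c(O)c(OC)c4)c(OC)c3)c(OC)c2)c(OC)c1
A7 | alternative 3 | trialdehyde with formyl at C4 of rings C, E and F and thirteen methyl ethers | COc1cc(OC)c(Oc2cc(OC)c(Oc3cc(OC)c(C=O)c(OC)c3Oc3cc(OC)c(Oc4cc(OC)c(C=O)c(OC)c4Oc4cc(OC)c(C=O)c(OC)c4)c(OC)c3)c(OC)c2)c(OC)c1
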